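- Over-reaction product is taken here as what target turns into: in the eta run it gains 25 percentage points between 0.333 d and 0.833 d, while target goes from 14.9 % to 18.9 %.

in all of them: initiator 5 mol%

| flask | substrate | partner | remark | time |
|---|---|---|---|---|
| eta | 25 mM | 5 equiv | run made earlier |  |
| alpha | 230 mM | 5 equiv | run made earlier |  |
| Sunday's | 20 mM | 5.00 equiv |  | 5.0 d |
| Thursday's | 40 mM | 5.00 equiv |  | 5.0 d |
| Friday's | 80 mM | 5.00 equiv |  | 5.0 d |
| Saturday's | 150 mM | 5.00 equiv |  | 5.0 d |

| run | time / d | target / % | over-reaction product / % | substrate / % |
|---|---|---|---|---|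
| eta | 0.333 | 14.9 | 12.5 | 71.9 |
| eta | 0.833 | 18.9 | 37.6 | 44.5 |
| eta | 1.67 | 17.0 | 60.7 | 20.2 |
| eta | 2.50 | 16.4 | 72.8 | 10.2 |
| eta | 4.00 | 15.8 | 81.3 | 2.8 |
| alpha | 0.333 | 4.3 | 59.2 | 37.2 |
| alpha | 0.833 | 2.4 | 89.5 | 8.8 |
| alpha | 1.67 | 0.7 | 98.8 | 0.8 |
| alpha | 2.50 | 0 | 100.3 | 0.5 |
| alpha | 4.00 | 0.6 | 100.1 | 0 |

(each reading ± 0.5 percentage points)

- "hardly changes" means that all values lie within two and a half points (for a concentration: within two and a half percent of the largest)

- share of target in all that became target or over-reaction product for Sunday's, Thursday's, Friday's, Saturday's, in this order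
- the course of these numbers from the first flask to the last (rises all the way / rises, then falls / falls, then rises / falls all the way / hardly changes)

- The quantity to carry is the early half-life of target, 0.233 d: ln(2) times the target standing, divided by its flow into over-reaction product, a pseudo-first-order half-life read between those two eta readings.
- One objection is that this half-life may not depend on the charge. The same reading in the alpha run gives 0.0383 d, shorter by a factor of 6.08 for a charge higher by 9.20. Alpha's two target readings, 4.3 % and 2.4 %, each carry a scatter of 0.5 points, so this reckoning scales the half-life inversely with concentration, as a direction rather than a law.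
- A second objection is that the half-life does not stay constant. Between 2.50 d and 4.00 d the eta readings give 1.97 d, longer by a factor of 8.45, so whatever consumes target fades during the eta run.
- The end state comes next. Eta's substrate stands at 2.8 % at 4.00 d, so the share at 5.0 d is taken as what survives of converted substrate.
- Scaled from eta, the late half-life runs from 2.46 d in Sunday's flask to 0.328 d in Saturday's. Sunday's charge is lower than eta's, so this reckoning puts Sunday's share above the 16.3 % read in the eta run at 4.00 d, and it has the row fall by a larger factor at each step.
- The forecast gives 21 %, 8 %, 2.5 % and 1 %, so falls all the way, and it says: “With only two concentrations, a monotonic fall is an assumption.” Its last factor, 2.50, is smaller than the one before, 3.20, and there it differs from this reckoning.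
- The flasks give 21.4 %, 6.51 %, 0.737 % and 0.0331 %: falls all the way.

    initiator → 2 initiating radical (k = 2.60 × 10⁻⁶ s⁻¹)
    substrate + initiating radical → chain carrier (k = 588 M⁻¹ s⁻¹)
    partner + chain carrier → target + initiating radical (k = 66.4 M⁻¹ s⁻¹)
    2 initiating radical → ended chains (k = 8.00 × 10⁶ M⁻¹ s⁻¹)
    partner + target → over-reaction product (k = 4.16 × 10⁻⁴ M⁻¹ s⁻¹)
    partner → decomposed reagent (k = 6.06 × 10⁻⁶ s⁻¹)

- In Sunday's flask, partner stands at 13.1 % of its charge at 2.50 d; the carried half-life, scaled to that flask's charge and that partner, becomes 2.23 d, and target stands at 20.4 % then and 20.8 % at 5.00 d. In Saturday's flask, partner stands at 13.1 % at the same time, the same scaling gives 0.296 d, shorter than 5.0 d, and target falls from 0.349 % to 0.0331 %.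

(The readings stem from a simulated flask for substances that don't exist; scatter was added.)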